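Readings and results come from a simulation on assumed constants.

**In the vessel.** The vessel holds the racemic substrates, reagent, free catalyst, racemization catalyst and impurity of the recipe called flask.

| flask | left-handed substrate | right-handed substrate | reagent | free catalyst | racemization catalyst | impurity | remark | time |
|---|---|---|---|---|---|---|---|---|
| theta | 0.25 M | 0.25 M | 3 equiv | 2 mol% | 3.9 mol% | 9 mM | run made earlier |  |
| zeta | 0.50 M | 0.50 M | 3 equiv | 2 mol% | 3.9 mol% | 4.5 mM | run made earlier |  |
| flask | 0.50 M | 0.50 M | 3.00 equiv | 2 mol% | 3.9 mol% | 9.0 mM |  | 5.0 h |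

| run | time / h | left-handed substrate / % | right-handed substrate / % | left-handed product / % |
|---|---|---|---|---|
| theta | 0.833 | 49.6 | 49.9 | 0 |
| theta | 1.50 | 49.8 | 50.1 | 0.4 |
| theta | 2.50 | 50.1 | 49.8 | 0.1 |
| theta | 3.00 | 49.2 | 49.8 | 0.3 |
| theta | 4.00 | 50.2 | 49.6 | 0.2 |
| theta | 5.00 | 49.8 | 50.3 | 0 |
| theta | 6.00 | 49.6 | 49.8 | 0 |
| zeta | 1.33 | 37.0 | 36.5 | 24.2 |
| zeta | 2.50 | 34.4 | 34.5 | 26.8 |
| zeta | 4.00 | 33.4 | 33.9 | 27.7 |
| zeta | 5.00 | 34.1 | 35.3 | 28.5 |
| zeta | 6.00 | 34.0 | 34.0 | 27.5 |

(standard deviation of a reading: 0.5 percentage points)

- part of the left-handed substrate and right-handed substrate charged together that has reacted at 5.0 h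
- excess of left-handed product over right-handed product in the product at 5.0 h
- excess of right-handed substrate over left-handed substrate among what is left of the two at 5.0 h

- free catalyst is single-handed; left-handed substrate and right-handed substrate are mirror images of each other, charged as a racemate, each of them at the stated concentration
- the numbers in the tables scatter by 0.5 percentage points (one standard deviation)
- an excess is below zero if the other one leads

**The margin.** We assume each impurity removes one free catalyst. The margin is then c(free catalyst) minus c(impurity), as charged. Theta has a margin of −4.00 mM, and its left-handed product stays within the scatter of zero. Zeta has 5.50 mM. Its substrates hold level from 4.00 h to 6.00 h, with 31.8% reacted on average. So we read the turnover number of a surviving catalyst, product formed per catalyst in the margin, as 57.8.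

**At the end.** The flask has a margin of 1.00 mM, less than its 10.0 mM of free catalyst. So we expect c near 5.78%. Zeta's substrates stay equal within the scatter, and its readings give an excess of 75.7%. We expect eS near zero and eP near that reading.

**Leave alone.** Keep both charges exact. The margin is a small difference, and our c follows it.

**The result.** The forecast gives c 10% (4% to 21%), eP 76% and eS 0%, saying “I lean towards the stronger poisoning”. Its c stands above ours. The flask gives c 6.86%, eP 76.3% and eS 0%.

    free catalyst + impurity → spent catalyst B (k = 26.6 M⁻¹ s⁻¹)
    reagent + free catalyst → spent catalyst C (k = 2.70 × 10⁻⁴ M⁻¹ s⁻¹)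
    reagent + free catalyst + left-handed substrate → free catalyst + left-handed product (k = 0.0339 M⁻² s⁻¹)
    left-handed substrate + racemization catalyst ⇌ right-handed substrate + racemization catalyst, rate k4*[racemization catalyst]*[left-handed substrate] forward; the back reaction follows from the equilibrium constant (k = 0.301 M⁻¹ s⁻¹)
    racemization catalyst → spent catalyst A (k = 9.22 × 10⁻⁷ s⁻¹)
    reagent + free catalyst + right-handed substrate → free catalyst + right-handed product (k = 0.00454 M⁻² s⁻¹)

**Two flasks.** The flask's c is above our 5.78%, and it equals 68.6 turnovers per catalyst in the margin, against 57.8 read from zeta. At 5.00 h, spent catalyst B holds 90.0% of the flask's catalyst and spent catalyst C holds 9.99%. The neighbouring flask with 8 mol% free catalyst has a margin of 31.0 mM. Multiplied by 57.8, that gives 1.79 M, more than the 1.00 M of substrates charged. That neighbouring flask reaches c 87.8% at 5.00 h, with 2.61% of its catalyst still free.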